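**Plan**
- Numbering of the target ring: C1 carbinol carbon, C2 CMe2, C3=C4, C5 (bearing the exocyclic CH2), C6, C7, C8=C9(Me), C10, C11. The retrosynthesis first cuts the vanillate C–O bond, then C6–C7 together with C4–C5. This releases allene, an E-alkenyl iodide at C4 and an allyl sulfone carbanion at C7.
- Enabling feature: C6–C7 is the middle bond of the 1,5-diene C9=C8–C7–C6–C5=CH2. C6, C5 and the exocyclic CH2 form a 2-substituted allyl unit with two equivalent CH2 ends (the three carbons of allene), attached to the E-olefin C3=C4 whose other neighbour C2 is quaternary.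
- Further cuts: C3=C4 (Takai olefination), C1–C2 (aldol), and the C7–C11 chain from geranyl bromide by oxidative cleavage.
- Forward: the chain is built linearly; the 11-membered ring, the 1,3-diene and the exocyclic methylene arise together in one palladium-catalysed three-component event. The sulfone and TBS helpers are then removed and the ester is installed last.
- Stereochemistry: C1 (R) comes from a reagent-controlled Kiyooka aldol; E-C8=C9 is carried from geranyl bromide; E-C3=C4 comes from the Takai reaction.

Key step: step 9

Assumption: the L-valine-derived oxazaborolidinone is taken to direct Si-face attack on aldehyde 4 (giving 3R); the configuration would be confirmed by Mosher analysis of 6, and the D-valine reagent would serve if the opposite sense were found.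

**Step 1**
Reactants: 1 geranyl bromide
Product: 2 [(2E)-3,7-dimethylocta-2,6-dien-1-yl]sulfonylbenzene (geranyl phenyl sulfone)
Conditions: PhSO2Na, DMF, rt
Reagents that add atoms: sodium benzenesulfinate (PhSO2Na), [Na+].[O-]S(=O)c1ccccc1
Why: SN2 S-alkylation of the sulfinate by the primary allylic bromide should give the allyl sulfone with the E-olefin of the geranyl unit intact.

**Step 2**
Reactants: 2 geranyl phenyl sulfone
Product: 3 2,2-dimethyl-3-[(3E)-3-methyl-5-(phenylsulfonyl)pent-3-en-1-yl]oxirane (racemic)
Conditions: mCPBA, CH2Cl2, 0 °C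
Reagents that add atoms: mCPBA, O=C(OO)c1cccc(Cl)c1
Why: Prilezhaev epoxidation should select the remote trisubstituted olefin because the other one is deactivated by the allylic sulfonyl group, and the racemic epoxide is consumed in step 3.

**Step 3**
Reactants: 3 terminal epoxide
Product: 4 (4E)-4-methyl-6-(phenylsulfonyl)hex-4-enal
Conditions: H5IO6, THF/H2O, 0 °C to rt
Reagents that add atoms: none
Why: Periodic acid opens the epoxide to the glycol and cleaves it in the same flask (glycol cleavage), the usual way to this aldehyde type from terminal epoxides of geranyl derivatives.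

**Step 4**
Reactants: 4 (4E)-4-methyl-6-(phenylsulfonyl)hex-4-enal; 5 1-methoxy-2-methyl-1-(trimethylsilyloxy)prop-1-ene
Product: 6 methyl (3R,6E)-3-hydroxy-2,2,6-trimethyl-8-(phenylsulfonyl)oct-6-enoate
Conditions: N-tosyl-L-valine, BH3·THF, CH2Cl2, 0 °C to rt; then 4 and 5, −78 °C; pH 7 buffer
Reagents that add atoms: none
Why: Mukaiyama aldol addition promoted by the chiral N-tosyl oxazaborolidinone (Kiyooka aldol), in which the boron-bound aldehyde should be attacked on its Si face to set the (R)-carbinol next to the new quaternary carbon.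

**Step 5**
Reactants: 6 β-hydroxy ester
Product: 7 methyl (3R,6E)-3-(tert-butyldimethylsilyloxy)-2,2,6-trimethyl-8-(phenylsulfonyl)oct-6-enoate
Conditions: TBSOTf, 2,6-lutidine, CH2Cl2, −78 to 0 °C
Reagents that add atoms: TBSOTf, CC(C)(C)[Si](C)(C)OS(=O)(=O)C(F)(F)F
Why: Silyl ether protection of the hindered secondary alcohol with the silyl triflate, so that the oxygen cannot capture the allylpalladium unit in step 9.

**Step 6**
Reactants: 7 silyl ether ester
Product: 8 (3R,6E)-3-(tert-butyldimethylsilyloxy)-2,2,6-trimethyl-8-(phenylsulfonyl)oct-6-en-1-ol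
Conditions: i-Bu2AlH, CH2Cl2, −78 to −20 °C
Reagents that add atoms: none
Why: Hydride reduction of the ester to the primary alcohol, with sulfone, silyl ether and olefin inert at low temperature.

**Step 7**
Reactants: 8 primary alcohol
Product: 9 (3R,6E)-3-(tert-butyldimethylsilyloxy)-2,2,6-trimethyl-8-(phenylsulfonyl)oct-6-enal
Conditions: Dess–Martin periodinane, CH2Cl2, 0 °C to rt
Reagents that add atoms: none
Why: Dess–Martin oxidation should give the aldehyde, which has no α-hydrogen and therefore cannot epimerise or eliminate.

**Step 8**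
Reactants: 9 α-quaternary aldehyde
Product: 10 tert-butyl{[(1E,4R,7E)-1-iodo-3,3,7-trimethyl-9-(phenylsulfonyl)nona-1,7-dien-4-yl]oxy}dimethylsilane
Conditions: CrCl2, CHI3, THF/1,4-dioxane, 0 °C to rt
Reagents that add atoms: iodoform, IC(I)I
Why: Takai olefination (geminal dichromium species from CHI3 and CrCl2) should convert the hindered aldehyde into the E-alkenyl iodide with the E preference typical of this reaction.

**Step 9**
Reactants: 10 E-alkenyl iodide allyl sulfone; 11 allene (propa-1,2-diene)
Product: 13 tert-butyl{[(1R,3E,8E)-2,2,9-trimethyl-5-methylidene-7-(phenylsulfonyl)cycloundeca-3,8-dien-1-yl]oxy}dimethylsilane (mixture of C7 epimers), via sodium allyl sulfone carbanion 12 (not isolated)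
Conditions: NaN(SiMe3)2 (1.0 equiv), THF, −78 °C; then added over 10 h to Pd(PPh3)4 (10 mol %), allene (5 equiv), THF, 50 °C, final 2 mM
Reagents that add atoms: none
Why: Proposed new method: zerovalent palladium inserts into the E-alkenyl iodide (retention; quaternary C2 leaves no β-hydrogen), the alkenylpalladium iodide adds to the central carbon of allene to give a 2-alkenyl-π-allylpalladium unit whose two CH2 ends are constitutionally equivalent, and the tethered α-sulfonyl allyl carbanion bonds to either end (outer-sphere attack or attack at palladium followed by reductive elimination give the same constitution), forming C6–C7 and returning zerovalent palladium. The closest known reaction type is the palladium-catalysed carboannulation of allenes by alkenyl or aryl halides bearing a tethered stabilised carbanion, known for five- to nine-membered rings, taken together with π-allylpalladium macrocyclisation and with capture of π-allylpalladium by α-sulfonyl carbanions; the 11-membered ring size and the allyl sulfone anion are the untested elements. The 11-membered carbocycle closes by attack at a terminal allyl carbon, formally 11-exo-tet on the σ-allyl form, under syringe-pump dilution. The only new stereocenter, the sulfone-bearing C7, is left uncontrolled and is erased in step 10, C1 is not touched, and both E-olefins are carried through unchanged. The step needs α- over γ-attack of the allyl sulfone anion, allene insertion before any direct alkenyl–carbanion coupling, and ring closure over oligomerisation or a second allene insertion: γ-attack or direct coupling would have to form a 9-membered ring holding an E-olefin, dilution disfavours intermolecular capture, the allene concentration is kept low, and exactly one equivalent of base avoids isomerising allene to propyne.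

**Step 10**
Reactants: 13 macrocyclic allyl sulfone
Product: 14 tert-butyl{[(1R,3E,8E)-2,2,9-trimethyl-5-methylidenecycloundeca-3,8-dien-1-yl]oxy}dimethylsilane
Conditions: Pd(dppp)Cl2 (10 mol %), LiBHEt3, THF, 0 °C to rt
Reagents that add atoms: none
Why: Palladium-catalysed reductive desulfonylation of an allylic sulfone, in which ionisation to the π-allylpalladium sulfinate and hydride delivery to the less substituted terminus (C7) should leave the trisubstituted E-olefin C8=C9 in place.

**Step 11**
Reactants: 14 macrocyclic silyl ether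
Product: 15 (1R,3E,8E)-2,2,9-trimethyl-5-methylidenecycloundeca-3,8-dien-1-ol
Conditions: n-Bu4NF, THF, 50 °C
Reagents that add atoms: none
Why: Fluoride-induced desilylation, warmed because the oxygen is flanked by the quaternary carbon.

**Step 12**
Reactants: 16 vanillic acid
Product: 18 4-(tert-butyldimethylsilyloxy)-3-methoxybenzoic acid, via bis-silylated vanillic acid 17 (not isolated)
Conditions: TBSCl, imidazole, DMF, rt; then AcOH/THF/H2O, rt
Reagents that add atoms: TBSCl, CC(C)(C)[Si](C)(C)Cl
Why: Silylation of both acidic groups followed by selective hydrolysis of the labile silyl ester should leave the phenol masked as its aryl silyl ether (protection).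

**Step 13**
Reactants: 15 macrocyclic alcohol; 18 4-(tert-butyldimethylsilyloxy)-3-methoxybenzoic acid
Product: 20 (1R,3E,8E)-2,2,9-trimethyl-5-methylidenecycloundeca-3,8-dien-1-yl 4-(tert-butyldimethylsilyloxy)-3-methoxybenzoate, via mixed anhydride 19 (not isolated)
Conditions: 2,4,6-trichlorobenzoyl chloride, Et3N, THF, rt; then 15, DMAP, toluene, 60 °C
Reagents that add atoms: none
Why: Yamaguchi esterification, in which DMAP opens the mixed anhydride at the unhindered aroyl carbonyl and the acylpyridinium acylates the hindered alcohol with retention at C1.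

**Step 14**
Reactants: 20 silyl-protected ester
Product: 21 (1R,3E,8E)-2,2,9-trimethyl-5-methylidenecycloundeca-3,8-dien-1-yl 4-hydroxy-3-methoxybenzoate (target)
Conditions: n-Bu4NF, AcOH, THF, 0 °C
Reagents that add atoms: none
Why: Buffered fluoride desilylation should cleave the aryl silyl ether much faster than it affects the hindered ester.

**Compound list**
1 | geranyl bromide, (2E)-1-bromo-3,7-dimethylocta-2,6-diene | CC(C)=CCC/C(C)=C/CBr | starting material
2 | [(2E)-3,7-dimethylocta-2,6-dien-1-yl]sulfonylbenzene | CC(C)=CCC/C(C)=C/CS(=O)(=O)c1ccccc1 | intermediate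
3 | 2,2-dimethyl-3-[(3E)-3-methyl-5-(phenylsulfonyl)pent-3-en-1-yl]oxirane (racemic) | CC1(C)OC1CC/C(C)=C/CS(=O)(=O)c1ccccc1 | intermediate
4 | (4E)-4-methyl-6-(phenylsulfonyl)hex-4-enal | O=CCC/C(C)=C/CS(=O)(=O)c1ccccc1 | intermediate
5 | 1-methoxy-2-methyl-1-(trimethylsilyloxy)prop-1-ene | COC(=C(C)C)O[Si](C)(C)C | starting material
6 | methyl (3R,6E)-3-hydroxy-2,2,6-trimethyl-8-(phenylsulfonyl)oct-6-enoate | COC(=O)C(C)(C)[C@H](O)CC/C(C)=C/CS(=O)(=O)c1ccccc1 | intermediate
7 | methyl (3R,6E)-3-(tert-butyldimethylsilyloxy)-2,2,6-trimethyl-8-(phenylsulfonyl)oct-6-enoate | COC(=O)C(C)(C)[C@H](O[Si](C)(C)C(C)(C)C)CC/C(C)=C/CS(=O)(=O)c1ccccc1 | intermediate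
8 | (3R,6E)-3-(tert-butyldimethylsilyloxy)-2,2,6-trimethyl-8-(phenylsulfonyl)oct-6-en-1-ol | OCC(C)(C)[C@H](O[Si](C)(C)C(C)(C)C)CC/C(C)=C/CS(=O)(=O)c1ccccc1 | intermediate
9 | (3R,6E)-3-(tert-butyldimethylsilyloxy)-2,2,6-trimethyl-8-(phenylsulfonyl)oct-6-enal | O=CC(C)(C)[C@H](O[Si](C)(C)C(C)(C)C)CC/C(C)=C/CS(=O)(=O)c1ccccc1 | intermediate
10 | tert-butyl{[(1E,4R,7E)-1-iodo-3,3,7-trimethyl-9-(phenylsulfonyl)nona-1,7-dien-4-yl]oxy}dimethylsilane | I/C=C/C(C)(C)[C@H](O[Si](C)(C)C(C)(C)C)CC/C(C)=C/CS(=O)(=O)c1ccccc1 | intermediate
11 | allene (propa-1,2-diene) | C=C=C | starting material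
12 | sodium salt of the α-sulfonyl allyl carbanion of 10 | [Na+].I/C=C/C(C)(C)[C@H](O[Si](C)(C)C(C)(C)C)CC/C(C)=C/[CH-]S(=O)(=O)c1ccccc1 | intermediate
13 | tert-butyl{[(1R,3E,8E)-2,2,9-trimethyl-5-methylidene-7-(phenylsulfonyl)cycloundeca-3,8-dien-1-yl]oxy}dimethylsilane (C7 epimers) | C=C1/C=C/C(C)(C)[C@H](O[Si](C)(C)C(C)(C)C)CC/C(C)=C/C(S(=O)(=O)c2ccccc2)C1 | intermediate
14 | tert-butyl{[(1R,3E,8E)-2,2,9-trimethyl-5-methylidenecycloundeca-3,8-dien-1-yl]oxy}dimethylsilane | C=C1/C=C/C(C)(C)[C@H](O[Si](C)(C)C(C)(C)C)CC/C(C)=C/CC1 | intermediate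
15 | (1R,3E,8E)-2,2,9-trimethyl-5-methylidenecycloundeca-3,8-dien-1-ol | C=C1/C=C/C(C)(C)[C@H](O)CC/C(C)=C/CC1 | intermediate
16 | vanillic acid (4-hydroxy-3-methoxybenzoic acid) | COc1cc(C(=O)O)ccc1O | starting material
17 | tert-butyldimethylsilyl 4-(tert-butyldimethylsilyloxy)-3-methoxybenzoate | COc1cc(C(=O)O[Si](C)(C)C(C)(C)C)ccc1O[Si](C)(C)C(C)(C)C | intermediate
18 | 4-(tert-butyldimethylsilyloxy)-3-methoxybenzoic acid | COc1cc(C(=O)O)ccc1O[Si](C)(C)C(C)(C)C | intermediate
19 | 4-(tert-butyldimethylsilyloxy)-3-methoxybenzoic 2,4,6-trichlorobenzoic anhydride | COc1cc(C(=O)OC(=O)c2c(Cl)cc(Cl)cc2Cl)ccc1O[Si](C)(C)C(C)(C)C | intermediate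
20 | (1R,3E,8E)-2,2,9-trimethyl-5-methylidenecycloundeca-3,8-dien-1-yl 4-(tert-butyldimethylsilyloxy)-3-methoxybenzoate | C=C1/C=C/C(C)(C)[C@H](OC(=O)c2ccc(O[Si](C)(C)C(C)(C)C)c(OC)c2)CC/C(C)=C/CC1 | intermediate
21 | (1R,3E,8E)-2,2,9-trimethyl-5-methylidenecycloundeca-3,8-dien-1-yl 4-hydroxy-3-methoxybenzoate | C=C1/C=C/C(C)(C)[C@H](OC(=O)c2ccc(O)c(OC)c2)CC/C(C)=C/CC1 | target

**Step count and risks**
Total step count: 14. Longest linear sequence: 13 steps (steps 1–11, 13 and 14; step 12 is a one-step side branch).

Steps most likely to fail: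

1. Step 9 (proposed new method). The ring closure may be overtaken by intermolecular capture of the allylpalladium unit (oligomerisation), by a second allene insertion before closure, or by ionisation of the allyl sulfone by zerovalent palladium. The fallback uses known chemistry and sets out from 10. Stille coupling with 2-(tributylstannyl)prop-2-en-1-ol (Pd(PPh3)4, CuI, CsF, DMF) would give (3E,6R,9E)-6-(tert-butyldimethylsilyloxy)-5,5,9-trimethyl-2-methylidene-11-(phenylsulfonyl)undeca-3,9-dien-1-ol F1. Appel bromination (CBr4, PPh3, CH2Cl2, 0 °C) would give (3E,6R,9E)-1-bromo-6-(tert-butyldimethylsilyloxy)-5,5,9-trimethyl-2-methylidene-11-(phenylsulfonyl)undeca-3,9-diene F2. Intramolecular alkylation of the sulfone carbanion (LiN(SiMe3)2, THF, high dilution, −78 to 0 °C), a classical macrocyclisation of terpenoid allyl sulfones in which SN2 and SN2' attack on the 2-(bromomethyl)diene give the same constitution, would return to the route at 13.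

2. Step 10. Hydride delivery to the tertiary allyl terminus, or syn/anti equilibration of the π-allylpalladium intermediate, would move the C8=C9 olefin or scramble its geometry. The fallback sets out from 13 and replaces the metal-hydride substitution by an electron-transfer cleavage: buffered sodium amalgam (Na/Hg, Na2HPO4, MeOH/THF, −20 °C) generates the allyl anion, which should be protonated kinetically at the less substituted carbon. It returns to the route at 14 and makes no new compound (F0).

3. Step 13. Acyl transfer to the hindered carbinol next to the quaternary carbon may be slow enough for anhydride scrambling to consume the activated acid. The fallback sets out from 18, which would be converted with 1-chloro-N,N,2-trimethylprop-1-en-1-amine (CH2Cl2, rt) into 4-(tert-butyldimethylsilyloxy)-3-methoxybenzoyl chloride F3. The lithium alkoxide of 15 (LiN(SiMe3)2, THF, −78 °C) would then be acylated directly by F3, returning to the route at 20.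

**Further compounds**
F1 | step 9 | (3E,6R,9E)-6-(tert-butyldimethylsilyloxy)-5,5,9-trimethyl-2-methylidene-11-(phenylsulfonyl)undeca-3,9-dien-1-ol | C=C(CO)/C=C/C(C)(C)[C@H](O[Si](C)(C)C(C)(C)C)CC/C(C)=C/CS(=O)(=O)c1ccccc1
F2 | step 9 | (3E,6R,9E)-1-bromo-6-(tert-butyldimethylsilyloxy)-5,5,9-trimethyl-2-methylidene-11-(phenylsulfonyl)undeca-3,9-diene | C=C(CBr)/C=C/C(C)(C)[C@H](O[Si](C)(C)C(C)(C)C)CC/C(C)=C/CS(=O)(=O)c1ccccc1
F0 | step 10 | none | none
F3 | step 13 | 4-(tert-butyldimethylsilyloxy)-3-methoxybenzoyl chloride | COc1cc(C(=O)Cl)ccc1O[Si](C)(C)C(C)(C)C
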